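## Retrosynthetic overview

1. Numbering: ring A is C1–C6 (C1 = CH carrying the side chain, C4 = C(Me)OH, C5 = CHBr). The diene is C7=C8–C9=C10 with a methyl on C7. Ring B is O plus C11–C15 (C11 = C(Me)O, C14 = CHBr, C15 = CMe2).
2. The strategy rests on ring B. Its C14–Br and C15–O bonds sit on neighbouring carbons and its oxygen is the C11 carbinol oxygen, so ring B is the Br+/OH adduct of a prenyl C14=C15 alkene. These two bonds are cut first, giving an open-chain C11 tertiary alcohol, and a vanadium bromoperoxidase forms them again.
3. C8–C9 is cut next (Heck reaction). This gives a ring A (E)-alkenyl iodide and the vinyl group of (S)-linalool, which supplies C9–C15 and the C11 stereocentre.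
4. The E-C7=C8 iodide comes from a C1 ethynyl group by methylalumination and iodination, and the alkyne comes from a methyl ketone. Direct CHI3/CrCl2 iodo-olefination of that ketone is avoided because ketones react slowly and without E/Z control.
5. Ring A is bought as (1S,2S,4R)-limonene-1,2-diol. C1 and C4 are kept, and C5–O becomes C5–Br with inversion through a cyclic sulfate. Ring order: A from the chiral pool, B closed in the last step.

Key step: step 10

Assumption: (S)-(+)-linalool (coriandrol) is bought in enantiomerically enriched form; any (R)-linalool in it would be carried through as the C11 epimer of 15.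

## Route

Step 1
Reactants: 1 (1S,2S,4R)-limonene-1,2-diol
Product: 3 keto diol 1-[(1R,3S,4S)-3,4-dihydroxy-4-methylcyclohexyl]ethan-1-one, via secondary ozonide 2 (not isolated)
Conditions: O3, CH2Cl2, −78 °C; then Me2S, −78 °C to rt
Reagents that add atoms: ozone, [O-][O+]=O
Why: Ozonolysis with reductive work-up (Criegee mechanism) cleaves the only C=C bond of 1, the isopropenyl group, to the C7 methyl ketone; it comes first because the later RuO4 oxidation would not spare an alkene, and none of the three stereocentres is touched.

Step 2
Reactants: 3 keto diol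
Product: 4 cyclic sulfite 1-[(3aS,5R,7aS)-7a-methyl-2-oxidohexahydro-1,3,2-benzodioxathiol-5-yl]ethan-1-one (both epimers at sulfur)
Conditions: SOCl2, Et3N, CH2Cl2, 0 °C
Reagents that add atoms: thionyl chloride, O=S(Cl)Cl
Why: In this cyclic sulfite formation from a 1,2-diol the secondary chlorosulfite is closed by the tertiary hydroxyl after a ring flip to the chair with both oxygens equatorial, only O–H bonds break so C4 and C5 keep their configuration, and Et3N removes HCl before it can ionise the tertiary carbinol.

Step 3
Reactants: 4 cyclic sulfite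
Product: 5 trans-fused cyclic sulfate 1-[(3aS,5R,7aS)-7a-methyl-2,2-dioxidohexahydro-1,3,2-benzodioxathiol-5-yl]ethan-1-one
Conditions: RuCl3·xH2O (cat.), NaIO4, MeCN/CH2Cl2/H2O, 0 °C
Reagents that add atoms: sodium periodate, [Na+].[O-]I(=O)(=O)=O
Why: Catalytic RuO4 oxidation of a cyclic sulfite to the cyclic sulfate acts quickly and only at sulfur, removes the sulfur stereocentre, and leaves the ketone and the carbon stereocentres alone.

Step 4
Reactants: 5 cyclic sulfate
Product: 7 bromohydrin ketone 1-[(1R,3R,4S)-3-bromo-4-hydroxy-4-methylcyclohexyl]ethan-1-one, via lithium bromoalkyl sulfate 6 (not isolated)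
Conditions: LiBr, THF, rt to reflux; then 20% aq. H2SO4, Et2O, rt
Reagents that add atoms: lithium bromide, [Li+].[Br-]
Why: In this SN2 opening of a cyclic sulfate by halide, bromide attacks the secondary C5 and not the fully substituted C4, with inversion, turning the 5S C–O bond into the 5R C–Br bond cis to the C4 oxygen; that oxygen stays bound as sulfate and cannot act as a neighbouring group, the acid hydrolysis breaks the S–O bond so C4 is retained, and 7 relaxes to the chair with bromine, C4 methyl and acetyl all equatorial, which makes the wanted C1 configuration the thermodynamic one.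

Step 5
Reactants: 7 bromohydrin ketone
Product: 8 silyl ether 1-[(1R,3R,4S)-3-bromo-4-methyl-4-(triethylsilyloxy)cyclohexyl]ethan-1-one
Conditions: TESOTf, 2,6-lutidine, CH2Cl2, −78 to 0 °C
Reagents that add atoms: triethylsilyl triflate, CC[Si](CC)(CC)OS(=O)(=O)C(F)(F)F
Why: Silylation of a hindered tertiary alcohol with a silyl triflate and a non-nucleophilic base masks the only acidic proton before the strong-base and organoaluminium steps, and at low temperature 2,6-lutidine is too weak to turn the ketone into its silyl enol ether.

Step 6
Reactants: 8 silyl ether ketone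
Product: 10 alkyne {[(1S,2R,4R)-2-bromo-4-ethynyl-1-methylcyclohexyl]oxy}triethylsilane, via enol phosphate 9 (not isolated)
Conditions: LDA, THF, −78 °C; ClP(O)(OEt)2, −78 °C to rt; then added to LDA (excess), THF, −78 to 0 °C; aq. NH4Cl
Reagents that add atoms: none
Why: In this methyl ketone to terminal alkyne conversion (enol phosphate formation, then β-elimination) LDA removes a methyl proton kinetically so C1 is not deprotonated, the enolate oxygen is phosphorylated and excess LDA expels diethyl phosphate; the equatorial C5–Br bond has no antiperiplanar hydrogen for E2, and the anionic side chain lies on the same ring face as bromine so it cannot reach the backside of C5.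

Step 7
Reactants: 10 alkyne
Product: 12 alkenyl iodide {[(1S,2R,4R)-2-bromo-4-[(1E)-1-iodoprop-1-en-2-yl]-1-methylcyclohexyl]oxy}triethylsilane, via alkenylalane 11 (not isolated)
Conditions: Me3Al, Cp2ZrCl2, CH2Cl2, 0 °C to rt; then I2, THF, −30 to 0 °C
Reagents that add atoms: trimethylaluminium, C[Al](C)C; iodine, II
Why: In the Negishi carboalumination the Cp2ZrCl2-catalysed syn addition of Me–Al across the terminal alkyne puts methyl on C7 and aluminium on C8, iodinolysis of the C–Al bond with retention gives the E-alkenyl iodide by mechanism, and Me3Al tolerates the silyl ether and the unactivated secondary bromide at or below room temperature.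

Step 8
Reactants: 12 silyl-protected alkenyl iodide
Product: 13 (1S,2R,4R)-2-bromo-4-[(1E)-1-iodoprop-1-en-2-yl]-1-methylcyclohexan-1-ol
Conditions: HF·pyridine, THF, 0 °C to rt
Reagents that add atoms: none
Why: Fluoride-driven Si–O cleavage (desilylation) frees the C4 hydroxyl at a stage where no acid-labile dienol is present yet, and the alkenyl iodide and alkyl bromide are inert to HF·pyridine.

Step 9
Reactants: 13 alkenyl iodide; 14 (S)-linalool
Product: 15 (1S,2R,4R)-2-bromo-4-[(2E,4E,6S)-6-hydroxy-6,10-dimethylundeca-2,4,9-trien-2-yl]-1-methylcyclohexan-1-ol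
Conditions: Pd(OAc)2 (cat.), n-Bu4NCl, NaHCO3, DMF, 40 °C
Reagents that add atoms: none
Why: In this Heck reaction under Jeffery conditions, zerovalent palladium formed in situ inserts into the C8–iodine bond with retention far faster than into the secondary C5–Br bond, syn carbopalladation of the monosubstituted vinyl group of 14 joins C8 to the terminal carbon C9, and because C11 carries no hydrogen the syn β-hydride elimination can only use C9–H and gives E-C9=C10; the hindered C14=C15 alkene, both free hydroxyls and the C11 stereocentre are not involved.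

Step 10
Reactants: 15 open-chain tertiary alcohol
Product: 16 target (1S,2R,4R)-2-bromo-4-{(2E,4E)-5-[(2S,5R)-5-bromo-2,6,6-trimethyloxan-2-yl]penta-2,4-dien-2-yl}-1-methylcyclohexan-1-ol
Conditions: vanadium bromoperoxidase (panel hit that gives the 14R bromide), KBr, H2O2 (1 equiv, syringe pump), Na3VO4 (trace), MES buffer pH 6.5 with 30 vol% t-BuOH, 25 °C
Reagents that add atoms: potassium bromide, [K+].[Br-]
Why: The peroxovanadate cofactor of the enzyme (pentavalent vanadium, which does not change its oxidation state) oxidises bromide with H2O2 to an enzyme-bound HOBr equivalent that hands Br+ to the C14=C15 alkene, and the C11 hydroxyl opens the bromonium ion at the tertiary carbon C15 anti to bromine, forming the C14–Br and C15–O bonds in one event. The closest known reaction type is the haloperoxidase-catalysed bromonium cyclisation and bromoetherification of terpene alkenols of the nerol and nerolidol kind, whose chemical counterpart is the bromoetherification of linalool-type alcohols with bromodienone reagents. Ring B closes in the 6-endo mode through a chair, because the positive charge of the bromonium ion sits on the gem-dimethyl carbon C15, and this disfavours the 5-exo attack at C14 that would give an oxolane. C14 is the only new stereocentre: 14R follows from Br+ delivery to the alkene face exposed in the chair with bromine and the dienyl arm equatorial and the C11 methyl axial, the substrate's own preference for this chair is small so the binding pocket has to fix the face, and C11 stays S because its C–O bond is not broken. The step needs chemoselectivity for C14=C15 over the C7–C10 diene, and the substrate helps because both diene termini are hindered (C7 carries ring A, C10 adjoins the quaternary C11), the C11 oxygen deactivates the diene inductively, bromonium transfer between alkenes is reversible and only the C14=C15 bromonium ion has a hydroxyl placed for fast irreversible closure, while slow feeding of H2O2 as limiting reagent keeps excess oxidant and singlet oxygen from building up. The ring A bromohydrin is a spectator, since its cis C4–OH/C5–Br pair cannot close to an epoxide at pH 6.5.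

## Compound list

1 | (1S,2S,4R)-limonene-1,2-diol | CC(=C)[C@@H]1CC[C@](C)(O)[C@@H](O)C1 | starting material
2 | secondary ozonide, (1S,2S,4R)-1-methyl-4-(3-methyl-1,2,4-trioxolan-3-yl)cyclohexane-1,2-diol (trioxolane carbon undefined) | CC1(OCOO1)[C@@H]2CC[C@](C)(O)[C@@H](O)C2 | intermediate
3 | 1-[(1R,3S,4S)-3,4-dihydroxy-4-methylcyclohexyl]ethan-1-one | CC(=O)[C@@H]1CC[C@](C)(O)[C@@H](O)C1 | intermediate
4 | trans-fused cyclic sulfite of 3 (both epimers at sulfur) | CC(=O)[C@@H]1CC[C@]2(C)OS(=O)O[C@H]2C1 | intermediate
5 | trans-fused cyclic sulfate of 3, (3aS,5R,7aS) | CC(=O)[C@@H]1CC[C@]2(C)OS(=O)(=O)O[C@H]2C1 | intermediate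
6 | lithium (1S,2R,4R)-4-acetyl-2-bromo-1-methylcyclohexyl sulfate | CC(=O)[C@@H]1CC[C@](C)(OS(=O)(=O)[O-])[C@H](Br)C1.[Li+] | intermediate
7 | 1-[(1R,3R,4S)-3-bromo-4-hydroxy-4-methylcyclohexyl]ethan-1-one | CC(=O)[C@@H]1CC[C@](C)(O)[C@H](Br)C1 | intermediate
8 | 1-[(1R,3R,4S)-3-bromo-4-methyl-4-(triethylsilyloxy)cyclohexyl]ethan-1-one | CC(=O)[C@@H]1CC[C@](C)(O[Si](CC)(CC)CC)[C@H](Br)C1 | intermediate
9 | 1-[(1R,3R,4S)-3-bromo-4-methyl-4-(triethylsilyloxy)cyclohexyl]ethenyl diethyl phosphate | C=C(OP(=O)(OCC)OCC)[C@@H]1CC[C@](C)(O[Si](CC)(CC)CC)[C@H](Br)C1 | intermediate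
10 | {[(1S,2R,4R)-2-bromo-4-ethynyl-1-methylcyclohexyl]oxy}triethylsilane | C#C[C@@H]1CC[C@](C)(O[Si](CC)(CC)CC)[C@H](Br)C1 | intermediate
11 | (E)-alkenyl(dimethyl)alane, Al on C8 cis to the C7 methyl | C/C(=C\[Al](C)C)[C@@H]1CC[C@](C)(O[Si](CC)(CC)CC)[C@H](Br)C1 | intermediate
12 | {[(1S,2R,4R)-2-bromo-4-[(1E)-1-iodoprop-1-en-2-yl]-1-methylcyclohexyl]oxy}triethylsilane | C/C(=C\I)[C@@H]1CC[C@](C)(O[Si](CC)(CC)CC)[C@H](Br)C1 | intermediate
13 | (1S,2R,4R)-2-bromo-4-[(1E)-1-iodoprop-1-en-2-yl]-1-methylcyclohexan-1-ol | C/C(=C\I)[C@@H]1CC[C@](C)(O)[C@H](Br)C1 | intermediate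
14 | (S)-linalool | C=C[C@@](C)(O)CCC=C(C)C | starting material
15 | (1S,2R,4R)-2-bromo-4-[(2E,4E,6S)-6-hydroxy-6,10-dimethylundeca-2,4,9-trien-2-yl]-1-methylcyclohexan-1-ol | C/C(=C\C=C\[C@@](C)(O)CCC=C(C)C)[C@@H]1CC[C@](C)(O)[C@H](Br)C1 | intermediate
16 | CNP0199463.1, (1S,2R,4R)-2-bromo-4-{(2E,4E)-5-[(2S,5R)-5-bromo-2,6,6-trimethyloxan-2-yl]penta-2,4-dien-2-yl}-1-methylcyclohexan-1-ol | C/C(=C\C=C\[C@]1(C)CC[C@@H](Br)C(C)(C)O1)[C@@H]1CC[C@](C)(O)[C@H](Br)C1 | target

## Step count and risks

Total step count: 10. Longest linear sequence: 10 steps (1 to 16). Compound 14 enters as bought at step 9.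

**Step 10 (highest risk).**
- What may go wrong:
  - Br+ is transferred to the conjugated diene instead of C14=C15.
  - The enzyme releases free HOBr, so facial control at C14 is lost.
  - 5-exo closure competes, or water captures the bromonium ion.
  - Turnover is low because the C20 substrate dissolves poorly.
- Fallback: it sets out from 14 and returns to the route at 16. The order of the two bond constructions is exchanged, so that no diene is present when bromine is introduced. (S)-Linalool 14 is bromoetherified chemically with 2,4,4,6-tetrabromocyclohexa-2,5-dien-1-one in MeNO2. In 14 the prenyl alkene is far more nucleophilic than the monosubstituted vinyl group. The pyran with bromine and vinyl both equatorial, (2S,5R)-5-bromo-2-ethenyl-2,6,6-trimethyloxane F1, is separated by chromatography from its C5 epimer and from the oxolane isomers. F1 is then coupled with 13 under the Heck conditions of step 9 to give 16.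

**Step 4.**
- What may go wrong:
  - The opening is slow, because in the trans-fused chair the axial acetyl group shields the backside of C5.
  - Ionisation at the tertiary C4 competes.
  - Elimination of the sulfate occurs.
  - C1 epimerises while the acetyl group is held axial.
- Fallback: it sets out from 3 and returns at 8. The cyclic activation is replaced by an acyclic leaving group on a differentiated diol.
  - Ac2O/pyridine acylates only the secondary hydroxyl, giving (1S,2S,5R)-5-acetyl-2-hydroxy-2-methylcyclohexyl acetate F2.
  - TESOTf/2,6-lutidine gives (1S,2S,5R)-5-acetyl-2-methyl-2-(triethylsilyloxy)cyclohexyl acetate F3.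
  - K2CO3/MeOH frees the secondary alcohol, 1-[(1R,3S,4S)-3-hydroxy-4-methyl-4-(triethylsilyloxy)cyclohexyl]ethan-1-one F4.
  - Tf2O/pyridine gives (1S,2S,5R)-5-acetyl-2-methyl-2-(triethylsilyloxy)cyclohexyl trifluoromethanesulfonate F5.
  - n-Bu4NBr in toluene displaces the axial triflate with inversion and gives 8.

**Step 6.**
- What may go wrong:
  - Excess LDA removes HBr.
  - The C1 hydrogen of the enol phosphate is removed, which forms an allene and erases C1.
  - Enolisation towards the methyl group is incomplete.
- Fallback: it sets out from 8 and returns at 12, so it replaces both steps 6 and 7 by an olefination. The boron–Wittig reaction of 8 with LiCH(Bpin)2 (from CH2(Bpin)2 and lithium 2,2,6,6-tetramethylpiperidide) should place boron trans to the bulky ring. It gives 2-{(1E)-2-[(1R,3R,4S)-3-bromo-4-methyl-4-(triethylsilyloxy)cyclohexyl]prop-1-en-1-yl}-4,4,5,5-tetramethyl-1,3,2-dioxaborolane F6, which is freed from any Z isomer by chromatography. Iodination with NaOH/I2 in THF, with retention, gives 12.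

## Further compounds

F1 | step 10 | (2S,5R)-5-bromo-2-ethenyl-2,6,6-trimethyloxane | C=C[C@]1(C)CC[C@@H](Br)C(C)(C)O1
F2 | step 4 | (1S,2S,5R)-5-acetyl-2-hydroxy-2-methylcyclohexyl acetate | CC(=O)[C@@H]1CC[C@](C)(O)[C@@H](OC(C)=O)C1
F3 | step 4 | (1S,2S,5R)-5-acetyl-2-methyl-2-(triethylsilyloxy)cyclohexyl acetate | CC(=O)[C@@H]1CC[C@](C)(O[Si](CC)(CC)CC)[C@@H](OC(C)=O)C1
F4 | step 4 | 1-[(1R,3S,4S)-3-hydroxy-4-methyl-4-(triethylsilyloxy)cyclohexyl]ethan-1-one | CC(=O)[C@@H]1CC[C@](C)(O[Si](CC)(CC)CC)[C@@H](O)C1
F5 | step 4 | (1S,2S,5R)-5-acetyl-2-methyl-2-(triethylsilyloxy)cyclohexyl trifluoromethanesulfonate | CC(=O)[C@@H]1CC[C@](C)(O[Si](CC)(CC)CC)[C@@H](OS(=O)(=O)C(F)(F)F)C1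
F6 | step 6 | 2-{(1E)-2-[(1R,3R,4S)-3-bromo-4-methyl-4-(triethylsilyloxy)cyclohexyl]prop-1-en-1-yl}-4,4,5,5-tetramethyl-1,3,2-dioxaborolane | C/C(=C\B1OC(C)(C)C(C)(C)O1)[C@@H]2CC[C@](C)(O[Si](CC)(CC)CC)[C@H](Br)C2
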